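**Reading time.** You read this flask at 15 h, later than the 8.00 h at which its dawn readings stop. The midnight run differs from it in one charge, the protic impurity, and does reach that time.

all flasks: starting material 49 mM; gas phase 25 mM (held); catalyst 9.8 mM

| run | protic impurity | remark | time |
|---|---|---|---|
| dawn | 9.8 mM | the very flask that is asked about, followed so far |  |
| midnight | 15 mM | run made earlier |  |
| flask | 9.80 mM |  | 15 h |

- dawn (time / h: product / %, starting material / %): 0.500: 3, 98; 1.33: 11, 91; 2.50: 25, 73; 4.00: 35, 58; 6.00: 54, 40; 8.00: 62, 28
- midnight (time / h: product / %, starting material / %): 2.50: 19, 73; 5.00: 46, 46; 8.00: 61, 25; 10.0: 65, 16; 12.0: 74, 10; 15.0: 76, 5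

(each reading ± 1.5 percentage points)

- the earlier runs were read with a standard deviation of 1.5 percentage points
- at the start none of the gas phase is in solution

1. product at 15 h, in percent of the starting material charged
2. concentration of dissolved gas in solution at 15 h, in percent of saturation

**What weighs.** Product is the consumed part of the starting material times the share of it that becomes product, so you need the remainder and the share. In the dawn run the starting material falls at 0.174 h⁻¹ between 2.50 h and 8.00 h. Extended to 15 h, that leaves 8.27%, and a rate off by 10 per cent shifts this by 1.1 percentage points. The same error in the share, read at dawn as 86.1%, moves the product by 7.9 points, more than the rate does. The share is the number to know well.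

**Side ratio.** If product and the missing material both form at first order in starting material, starting material cancels from their ratio, and integration leaves a share that does not depend on it. Take the side ratio: accumulated missing material per accumulated product, divided by the equivalents of impurity to starting material, which the last midnight reading puts at 0.817. The dawn run at 8.00 h reads 0.806. Your estimate for this flask is therefore 78.9%.

**The result.** The forecast stands higher than this at 80%, with 94% of saturation, holding that “the side loss is impurity-linked”; the flask gives 81.7% and 94.9%.

    gas phase ⇌ dissolved gas, rate k1*(csat - [dissolved gas]) (kL = 0.710 h⁻¹)
    starting material + dissolved gas + catalyst → catalyst + product (k = 1600 L² mol⁻² h⁻¹)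
    starting material + protic impurity → quenched substrate (k = 2.90 L mol⁻¹ h⁻¹)
    dissolved gas + catalyst ⇌ idle complex, settled at all times (K = 41.0 L mol⁻¹)
    2 starting material → homo dimer (k = 7.70 × 10⁻⁴ L mol⁻¹ h⁻¹)

**Neighbouring flask.** On this flask, the simulated remainder of 7.0% and the side ratio give 80.0% against the 81.7% found. The neighbour is charged with 39 mM of protic impurity, which is 0.796 equiv to the starting material. The side ratio puts its missing material per product at 0.650, and with 2.8% of the starting material left, the reckoning gives 58.9%. That neighbour holds 37.2% as quenched substrate and 60.0% as product.

The data stem from a simulated flask for substances that don't exist.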